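## Retrosynthetic overview

1. Target 14 ⇐ selective saponification of the vinylogous methyl ester next to the alkyl group in dimethoxyquinone 12 ⇐ oxidative aryl–O cleavage of the bridged aryl ether 11 (the oxygen stays on C-4a).
2. 11 ⇐ C-4a–O bond: intramolecular, demethylative Markovnikov hydro-etherification of the ring B alkene of 10 by an ortho-methoxy oxygen (sets C-4a and closes an oxepane).
3. 10 ⇐ aryl–CH2 bond: 2,3,5,6-tetramethoxyphenyllithium + neopentyl aldehyde 6, then benzylic deoxygenation.
4. 6 ⇐ endo Diels–Alder reaction of diene 4 with (Z)-2-methylbut-2-enal 5 (forms ring B and C-1, C-2, C-8a); 4 ⇐ 2,2-dimethylcyclohexanone 1 (ring A, bought).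
5. Ring order: ring A (bought) → ring B (cycloaddition) → arene attached → oxepane bridge (C–O) → bridge opened to the quinone.

Assumption: (Z)-2-methylbut-2-enal (angelic aldehyde) is bought and distilled cold before use; decalin stereodescriptors follow naphthalene numbering (C-1 quaternary, C-2 CHMe, C-4a carbinol, C-8a ring-fusion CH).

## Route

Step 1
Reactants: 1 2,2-dimethylcyclohexan-1-one
Product: 3 6,6-dimethylcyclohex-1-en-1-yl trifluoromethanesulfonate, via lithium enolate 2 (not isolated)
Conditions: LiN(i-Pr)2, THF, −78 °C; PhNTf2, −78 °C to rt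
Reagents that add atoms: N-phenylbis(trifluoromethanesulfonimide), O=S(=O)(N(c1ccccc1)S(=O)(=O)C(F)(F)F)C(F)(F)F
Why: The ketone has a single enolisable α-carbon, so enolate formation and O-sulfonylation (enol triflate synthesis) give one regioisomer; no stereocentre is formed.

Step 2
Reactants: 3 6,6-dimethylcyclohex-1-en-1-yl trifluoromethanesulfonate
Product: 4 1-ethenyl-6,6-dimethylcyclohex-1-ene
Conditions: Bu3SnCH=CH2, Pd(PPh3)4 (zerovalent palladium, 3 mol %), LiCl, THF, 65 °C
Reagents that add atoms: tributyl(vinyl)stannane, C=C[Sn](CCCC)(CCCC)CCCC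
Why: Stille coupling of an enol triflate with a vinylstannane is a standard entry to 2-substituted 1,3-dienes and tolerates the neighbouring quaternary carbon; no stereocentre is formed.

Step 3
Reactants: 4 1-ethenyl-6,6-dimethylcyclohex-1-ene; 5 (Z)-2-methylbut-2-enal
Product: 6 (1S,2S,8aR)-1,2,5,5-tetramethyl-1,2,3,5,6,7,8,8a-octahydronaphthalene-1-carbaldehyde
Conditions: (S)-3,3-diphenyl-1-(2-methylphenyl)tetrahydro-1H,3H-pyrrolo[1,2-c][1,3,2]oxazaborole (C24H24BNO, 20 mol %), HN(SO2CF3)2 (18 mol %), CH2Cl2, −78 to −40 °C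
Reagents that add atoms: none
Why: Oxazaborolidinium-catalysed enantioselective Diels–Alder reaction, in which the enal β-carbon bonds to the unsubstituted diene terminus ("ortho" orientation), the endo formyl group together with the Z geometry places CHO, the C-2 methyl and the ring A bond at C-8a all cis, and the catalyst (formyl C–H···O binding mode of 2-substituted enals, assigned by analogy with simpler 2-substituted acroleins) exposes the Re face of the enal C-2, fixing 1S,2S,8aR.

Step 4
Reactants: 6 (1S,2S,8aR)-1,2,5,5-tetramethyl-1,2,3,5,6,7,8,8a-octahydronaphthalene-1-carbaldehyde; 7 1,2,4,5-tetramethoxybenzene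
Product: 10 3-{[(1S,2S,8aS)-1,2,5,5-tetramethyl-1,2,3,5,6,7,8,8a-octahydronaphthalen-1-yl]methyl}-1,2,4,5-tetramethoxybenzene, via aryllithium 8 (not isolated), via lithium alkoxide 9 (not isolated)
Conditions: 7, n-BuLi, THF, 0 °C to rt; 6, −78 to 0 °C; then Li, NH3(l)/THF, −78 °C; NH4Cl
Reagents that add atoms: none
Why: Directed ortho-lithiation between two methoxy groups, 1,2-addition to the non-enolisable neopentyl aldehyde and dissolving-metal hydrogenolysis of the benzylic C–O bond (tandem arylation–reductive deoxygenation) remove the new carbinol centre, so its configuration is irrelevant, and the isolated trisubstituted alkene is not reduced.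

Step 5
Reactants: 10 3-{[(1S,2S,8aS)-1,2,5,5-tetramethyl-1,2,3,5,6,7,8,8a-octahydronaphthalen-1-yl]methyl}-1,2,4,5-tetramethoxybenzene
Product: 11 bridged aryl ether: (1S,2S,4aR,8aS)-1,2,5,5-tetramethyldecahydronaphthalene (trans-fused) whose C-4a oxygen is O-2 of a 3,5,6-trimethoxyphenyl ring and whose C-1 carries the CH2 bonded to C-1 of that ring (arene-fused oxepane bridging C-1 and C-4a)
Conditions: [N,N′-bis(3,5-di-tert-butylsalicylidene)-1,2-cyclohexanediaminato]cobalt (C36H52CoN2O2, divalent cobalt, 5 mol %), N-fluoro-2,4,6-trimethylpyridinium triflate (1.5 equiv), PhSiH3 (1.5 equiv), PhCF3, 0 °C to rt, argon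
Reagents that add atoms: none
Why: Proposed new method: cobalt-hydride hydrogen-atom transfer to the alkene CH gives the tertiary C-4a radical, which is oxidised through an alkylcobalt species (tetravalent cobalt) to a cation equivalent (radical-polar crossover); the twisted, hence nucleophilic, ortho-methoxy oxygen on the pseudo-axial CH2 arm at C-1 can reach C-4a only from the same face (seven-membered, 1,3-diaxial bridge), so the C–O bond, the 4aR centre and the trans ring fusion are set by geometry, and the aryl(methyl)oxonium is demethylated by the released 2,4,6-collidine; the closest known reaction types are the cobalt–salen/N-fluoropyridinium/silane Markovnikov hydroalkoxylation of unactivated alkenes with alcohol or methyl ether (deprotective) nucleophiles forming five- and six-membered rings, and the demethylative electrophilic cyclisation of ortho-alkynylanisoles.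

Step 6
Reactants: 11 bridged aryl ether
Product: 12 3-{[(1S,2S,4aR,8aS)-4a-hydroxy-1,2,5,5-tetramethyldecahydronaphthalen-1-yl]methyl}-2,5-dimethoxycyclohexa-2,5-diene-1,4-dione
Conditions: (NH4)2Ce(NO3)6 (tetravalent cerium, 2.5 equiv), MeCN/H2O 2:1, 0 °C, 15 min
Reagents that add atoms: water, O
Why: Oxidative dealkylation of a para-dialkoxyarene, in which water adds ipso at the para pair formed by the bridge oxygen and the planar methoxy group (the better-conjugated pair, since the other pair contains a perpendicular methoxy group), so one carbon loses methanol and the other has its aryl–O bond cut with the oxygen left on C-4a (retention, as in chroman-to-hydroxyalkylquinone oxidations).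

Step 7
Reactants: 12 3-{[(1S,2S,4aR,8aS)-4a-hydroxy-1,2,5,5-tetramethyldecahydronaphthalen-1-yl]methyl}-2,5-dimethoxycyclohexa-2,5-diene-1,4-dione
Product: 14 2-hydroxy-3-{[(1S,2S,4aR,8aS)-4a-hydroxy-1,2,5,5-tetramethyldecahydronaphthalen-1-yl]methyl}-5-methoxycyclohexa-2,5-diene-1,4-dione, via potassium quinonolate 13 (not isolated)
Conditions: KOH (2 M aq.), MeOH, 0 °C to rt; then 1 M HCl
Reagents that add atoms: potassium hydroxide, [K+].[OH-]
Why: Addition–elimination (vinylogous ester saponification) in which hydroxide displaces the methoxy group twisted out of conjugation by the flanking alkyl substituent, the selectivity relied on for 3-alkyl-2,5-dimethoxybenzoquinones, while the product is protected as its quinonolate and the tertiary alcohol is inert to base.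

## Compound list

1 | 2,2-dimethylcyclohexan-1-one | CC1(C)CCCCC1=O | starting material
2 | lithium 6,6-dimethylcyclohex-1-en-1-olate | [Li]OC1=CCCCC1(C)C | intermediate (not isolated)
3 | 6,6-dimethylcyclohex-1-en-1-yl trifluoromethanesulfonate | CC1(C)CCCC=C1OS(=O)(=O)C(F)(F)F | intermediate
4 | 1-ethenyl-6,6-dimethylcyclohex-1-ene | C=CC1=CCCCC1(C)C | intermediate
5 | (Z)-2-methylbut-2-enal | C/C=C(/C)C=O | starting material
6 | (1S,2S,8aR)-1,2,5,5-tetramethyl-1,2,3,5,6,7,8,8a-octahydronaphthalene-1-carbaldehyde | O=C[C@@]1(C)[C@@H](C)CC=C2[C@H]1CCCC2(C)C | intermediate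
7 | 1,2,4,5-tetramethoxybenzene | COc1cc(OC)c(OC)cc1OC | starting material
8 | (2,3,5,6-tetramethoxyphenyl)lithium | [Li]c1c(OC)c(OC)cc(OC)c1OC | intermediate (not isolated)
9 | lithium [(1S,2S,8aR)-1,2,5,5-tetramethyl-1,2,3,5,6,7,8,8a-octahydronaphthalen-1-yl](2,3,5,6-tetramethoxyphenyl)methanolate, both carbinol epimers | [Li]OC(c1c(OC)c(OC)cc(OC)c1OC)[C@@]2(C)[C@@H](C)CC=C3[C@H]2CCCC3(C)C | intermediate (not isolated)
10 | 3-{[(1S,2S,8aS)-1,2,5,5-tetramethyl-1,2,3,5,6,7,8,8a-octahydronaphthalen-1-yl]methyl}-1,2,4,5-tetramethoxybenzene | COc1cc(OC)c(OC)c(C[C@@]2(C)[C@@H](C)CC=C3[C@H]2CCCC3(C)C)c1OC | intermediate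
11 | bridged aryl ether: (1S,2S,4aR,8aS)-trans-decalin, C-4a–O bonded to C-2 of the 3,5,6-trimethoxyphenyl ring, C-1–CH2 bonded to C-1 of that ring | COc1cc(OC)c2c(c1OC)C[C@@]3(C)[C@@H](C)CC[C@@]4(O2)[C@H]3CCCC4(C)C | intermediate
12 | 3-{[(1S,2S,4aR,8aS)-4a-hydroxy-1,2,5,5-tetramethyldecahydronaphthalen-1-yl]methyl}-2,5-dimethoxycyclohexa-2,5-diene-1,4-dione | COC1=CC(=O)C(OC)=C(C[C@@]2(C)[C@@H](C)CC[C@@]3(O)[C@H]2CCCC3(C)C)C1=O | intermediate
13 | potassium salt (quinonolate) of 14 | COC1=CC(=O)C([O-])=C(C[C@@]2(C)[C@@H](C)CC[C@@]3(O)[C@H]2CCCC3(C)C)C1=O.[K+] | intermediate (not isolated)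
14 | 2-hydroxy-3-{[(1S,2S,4aR,8aS)-4a-hydroxy-1,2,5,5-tetramethyldecahydronaphthalen-1-yl]methyl}-5-methoxycyclohexa-2,5-diene-1,4-dione | COC1=CC(=O)C(O)=C(C[C@@]2(C)[C@@H](C)CC[C@@]3(O)[C@H]2CCCC3(C)C)C1=O | target

## Step count and risks

Total steps: 7. Longest linear sequence: 7 (1 → 14; 5 and 7 are bought).

Three steps most likely to fail:

- **Step 3.** The Z-enal may isomerise to the E-enal on the Lewis acid, which would give the C-2 epimer, and the enantioselectivity is untested for this dienophile. The fallback sets out from 4 and comes back at 6; it replaces the catalytic asymmetric step by a ring-locked dienophile and a resolution. Diene 4 and commercial 3-methylfuran-2(5H)-one (EtAlCl2, CH2Cl2, 0 °C; lactone carbonyl endo, geometry fixed by the ring) give the racemic cis-fused γ-lactone of (1R,2S,8aR)-2-(hydroxymethyl)-1,5,5-trimethyl-1,2,3,5,6,7,8,8a-octahydronaphthalene-1-carboxylic acid F1, whose enantiomers are separated by preparative chiral SFC. PhSeNa (from PhSeSePh and NaBH4, DMF, 120 °C) opens the lactone at the O–CH2 carbon to (1R,2S,8aR)-1,5,5-trimethyl-2-[(phenylselanyl)methyl]-1,2,3,5,6,7,8,8a-octahydronaphthalene-1-carboxylic acid F2. Bu3SnH/AIBN (benzene, 80 °C) converts CH2SePh into the C-2 methyl group of (1S,2S,8aR)-1,2,5,5-tetramethyl-1,2,3,5,6,7,8,8a-octahydronaphthalene-1-carboxylic acid F3. LiAlH4 (THF, reflux) gives [(1S,2S,8aR)-1,2,5,5-tetramethyl-1,2,3,5,6,7,8,8a-octahydronaphthalen-1-yl]methanol F4, and Dess–Martin periodinane (CH2Cl2, rt) returns aldehyde 6.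

- **Step 5 (the proposed new step).** The seven-membered closure by an aryl methyl ether oxygen may lose to 1,2-methyl shift from the gem-dimethyl carbon, to elimination, or to fluorination. The fallback uses known chemistry, sets out from 10 and comes back at 12. Oxymercuration–demercuration (Hg(OAc)2, divalent mercury, THF/H2O, rt; then NaBH4, NaOH) gives 3-{[(1S,2S,4aR,8aS)-4a-hydroxy-1,2,5,5-tetramethyldecahydronaphthalen-1-yl]methyl}-1,2,4,5-tetramethoxybenzene F5. Anti addition is expected to set the centre: the mercurinium ion forms on the face opposite the axial arylmethyl arm and water attacks the tertiary carbon axially from the other face. Any aryl-mercury species formed on the electron-rich ring is reduced back to C–H by NaBH4. Oxidation of the now symmetric arene of F5 with (NH4)2Ce(NO3)6 (MeCN/H2O, 0 °C) gives 12 without a regiochemical question.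

- **Step 6.** The oxidation may take place across the other para pair of oxygens and keep the bridge. The fallback sets out from 11 and comes back at 12; it opens the bridge by transetherification instead of by oxidative aryl–O cleavage. The same oxidant then gives the bridged vinylogous-ester quinone F6, in which the C-4a oxygen is bonded to C-2 of a 5-methoxy-1,4-benzoquinone whose C-3 carries the CH2 to decalin C-1 ((1S,2S,4aR,8aS)). NaOMe in MeOH (0 °C to rt) adds to the quinone carbon that bears the bridge oxygen and expels the tertiary alkoxide, which gives 12. Attack at the other methoxy-bearing carbon is a degenerate exchange, so both oxidation outcomes converge on 12.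

Further compounds
F1 | step 3 | γ-lactone of (1R,2S,8aR)-2-(hydroxymethyl)-1,5,5-trimethyl-1,2,3,5,6,7,8,8a-octahydronaphthalene-1-carboxylic acid (made racemic, resolved by chiral SFC; enantiomer carried on shown) | O=C1OC[C@H]2CC=C3[C@@H](CCCC3(C)C)[C@@]12C
F2 | step 3 | (1R,2S,8aR)-1,5,5-trimethyl-2-[(phenylselanyl)methyl]-1,2,3,5,6,7,8,8a-octahydronaphthalene-1-carboxylic acid | OC(=O)[C@@]1(C)[C@@H](C[Se]c2ccccc2)CC=C3[C@H]1CCCC3(C)C
F3 | step 3 | (1S,2S,8aR)-1,2,5,5-tetramethyl-1,2,3,5,6,7,8,8a-octahydronaphthalene-1-carboxylic acid | OC(=O)[C@@]1(C)[C@@H](C)CC=C2[C@H]1CCCC2(C)C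
F4 | step 3 | [(1S,2S,8aR)-1,2,5,5-tetramethyl-1,2,3,5,6,7,8,8a-octahydronaphthalen-1-yl]methanol | OC[C@@]1(C)[C@@H](C)CC=C2[C@H]1CCCC2(C)C
F5 | step 5 | 3-{[(1S,2S,4aR,8aS)-4a-hydroxy-1,2,5,5-tetramethyldecahydronaphthalen-1-yl]methyl}-1,2,4,5-tetramethoxybenzene | COc1cc(OC)c(OC)c(C[C@@]2(C)[C@@H](C)CC[C@@]3(O)[C@H]2CCCC3(C)C)c1OC
F6 | step 6 | bridged vinylogous-ester quinone: 5-methoxy-1,4-benzoquinone with O-2 bonded to C-4a and C-3–CH2 bonded to C-1 of the (1S,2S,4aR,8aS)-1,2,5,5-tetramethyldecahydronaphthalene | COC1=CC(=O)C2=C(C1=O)C[C@@]3(C)[C@@H](C)CC[C@@]4(O2)[C@H]3CCCC4(C)C
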